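**Plan**

1. Retrosynthesis: the two O–benzyl bonds and the C3–C4 unsaturation of unit A (the 7-methoxycoumarin half) are removed first. The O1–C8a bond of unit A is then cut (retro-Baeyer–Villiger) to indan-1-one 15, and the diaryl ether bond at C8 of unit A is cut to fluoroindanone 5 and phenol 14.
2. Enabling feature: in unit A the lactone oxygen O1 sits on C8a, ortho to the ether-bearing C8. A ketone carbon on that same carbon (C1 on C7a of an indan-1-one) first activates the neighbouring C7–F bond for fluoride displacement and is afterwards exchanged for O1.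
3. Forward, fragments: the cyclopentanone of 5 is closed by a Nazarov-type cyclisation (step 3). The pyranone of unit B is closed by Wittig olefination–lactonisation (step 4), and its C8 hydroxyl comes from formylation and Dakin oxidation (steps 6 and 7).
4. Forward, union and end game: SNAr joins the halves (step 8), ring expansion gives the lactone of unit A (step 9), DDQ aromatises it to the coumarin (step 10) and BCl3 frees the two phenols (step 11).
5. Stereochemistry: the target has no stereogenic element. The only stereocentre on the route, the carbinol carbon of racemic 3, is erased in step 2.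

Key step: step 9

**Route**

Step 1
Reactants: 1 2-fluoro-3-methoxybenzaldehyde; 2 vinylmagnesium bromide
Product: 3 rac-1-(2-fluoro-3-methoxyphenyl)prop-2-en-1-ol
Conditions: CH2=CHMgBr (1.2 equiv), THF, −78 → 0 °C; aq. NH4Cl
Reagents that add atoms: vinylmagnesium bromide (2), C=C[Mg]Br
Why: Grignard 1,2-addition to an aryl aldehyde is fast at low temperature and the aryl fluoride is inert to the reagent; the carbinol centre is formed racemic and is removed in step 2.

Step 2
Reactants: 3 rac-1-(2-fluoro-3-methoxyphenyl)prop-2-en-1-ol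
Product: 4 1-(2-fluoro-3-methoxyphenyl)prop-2-en-1-one
Conditions: Dess–Martin periodinane, CH2Cl2, 0 °C → rt; crude enone used at once
Reagents that add atoms: none
Why: Dess–Martin oxidation of a secondary allylic benzylic alcohol is mild and non-acidic, so the polymerisation-prone aryl vinyl ketone can be carried forward without storage.

Step 3
Reactants: 4 1-(2-fluoro-3-methoxyphenyl)prop-2-en-1-one
Product: 5 7-fluoro-6-methoxyindan-1-one
Conditions: CF3SO3H, ClCH2CH2Cl, 0 → 50 °C
Reagents that add atoms: none
Why: Superacid-promoted Nazarov-type cyclisation of an aryl vinyl ketone: the O-protonated enone closes onto the only free ortho carbon (the other carries fluorine), a position para to the methoxy donor, and rearomatisation gives the indan-1-one with fluorine at C7 and methoxy at C6.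

Step 4
Reactants: 6 2,4,6-trihydroxybenzaldehyde; 7 ethyl (triphenylphosphoranylidene)acetate
Product: 9 5,7-dihydroxy-2H-chromen-2-one (5,7-dihydroxycoumarin), via trihydroxycinnamate ester 8 (not isolated)
Conditions: Ph3P=CHCO2Et (1.5 equiv), PhNEt2, reflux
Reagents that add atoms: ethyl (triphenylphosphoranylidene)acetate (7), CCOC(=O)C=P(c1ccccc1)(c1ccccc1)c1ccccc1
Why: Wittig olefination of a salicylaldehyde with a stabilised ylide, followed by thermal E/Z isomerisation and lactonisation in hot N,N-diethylaniline, is the standard entry to coumarins unsubstituted at C3 and C4; the symmetry of 6 makes the two ortho hydroxyls equivalent, so one coumarin results.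

Step 5
Reactants: 9 5,7-dihydroxy-2H-chromen-2-one
Product: 10 5,7-bis(benzyloxy)-2H-chromen-2-one
Conditions: BnBr (2.4 equiv), K2CO3, DMF, 50 °C
Reagents that add atoms: benzyl bromide, BrCc1ccccc1
Why: Williamson etherification of two unchelated, acidic coumarin phenols; the lactone tolerates anhydrous carbonate.

Step 6
Reactants: 10 5,7-bis(benzyloxy)-2H-chromen-2-one
Product: 12 5,7-bis(benzyloxy)-2-oxo-2H-chromene-8-carbaldehyde, via aryliminium chloride 11 (not isolated)
Conditions: POCl3, DMF, 0 → 70 °C; then H2O, 60 °C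
Reagents that add atoms: N,N-dimethylformamide, CN(C)C=O; water, O
Why: Vilsmeier–Haack formylation should go to C8, which is para to the 5-benzyloxy group, ortho to the 7-benzyloxy group and to the ring oxygen, and less hindered than C6 between two benzyloxy groups; benzyl ethers tolerate the reagent.

Step 7
Reactants: 12 5,7-bis(benzyloxy)-2-oxo-2H-chromene-8-carbaldehyde
Product: 14 5,7-bis(benzyloxy)-8-hydroxy-2H-chromen-2-one, via aryl formate 13 (not isolated)
Conditions: mCPBA, CH2Cl2, 0 °C → rt; then Et3N, MeOH, rt
Reagents that add atoms: 3-chloroperbenzoic acid, OOC(=O)c1cccc(Cl)c1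
Why: Dakin-type Baeyer–Villiger oxidation of an aldehyde flanked by two ortho oxygen donors proceeds with aryl migration to the formate, which mild methanolysis cleaves without opening the coumarin; the electron-poor C3–C4 alkene does not react with the peracid.

Step 8
Reactants: 5 7-fluoro-6-methoxyindan-1-one; 14 5,7-bis(benzyloxy)-8-hydroxy-2H-chromen-2-one
Product: 15 7-{[5,7-bis(benzyloxy)-2-oxo-2H-chromen-8-yl]oxy}-6-methoxyindan-1-one
Conditions: K2CO3, DMSO, 90 °C, N2
Reagents that add atoms: none
Why: Nucleophilic aromatic substitution by addition–elimination: the C1 carbonyl, held coplanar with the arene by the five-membered ring, stabilises the Meisenheimer adduct at the ortho carbon C7, fluoride is the best leaving group for this mechanism, and phenoxide displacement of fluoride from 7-fluoroindan-1-ones and 2-fluoroaryl ketones is established; the phenoxide of 14 is flanked only by oxygen substituents, which are small at the ipso atom.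

Step 9
Reactants: 15 7-{[5,7-bis(benzyloxy)-2-oxo-2H-chromen-8-yl]oxy}-6-methoxyindan-1-one
Product: 16 8-{[5,7-bis(benzyloxy)-2-oxo-2H-chromen-8-yl]oxy}-7-methoxychroman-2-one
Conditions: mCPBA (1.5 equiv), CF3CO2H, CH2Cl2, 0 °C → rt, dark
Reagents that add atoms: 3-chloroperbenzoic acid, OOC(=O)c1cccc(Cl)c1
Why: Under trifluoroacetic acid catalysis the peracid adds to the C1 carbonyl of 15, and the tetrahedral peroxyester adduct collapses by a 1,2-shift of the aryl carbon C7a from C1 to the proximal peroxide oxygen with loss of 3-chlorobenzoate, which creates the O1–C8a bond of unit A. The closest known reaction type is the Baeyer–Villiger oxidation of indan-1-ones to 3,4-dihydrocoumarins, in which the aryl carbon migrates in preference to the ring methylene. The six-membered lactone arises by one-atom ring expansion of the cyclopentanone (oxygen insertion into the C1–C7a bond), not by a new cyclisation, and no stereocentre is formed. The selectivity needed is migration of C7a instead of C2; it is secured by the ortho aryloxy donor on C7, which stabilises positive charge on the migrating carbon, by the acid, which favours the aryl shift, and by the poor migratory aptitude of a primary alkyl carbon. Chemoselectivity over unit B should hold because its only free ring position (C6) belongs to an arene deactivated by conjugation with the lactone carbonyl and the coumarin C3–C4 alkene is electron-poor, provided the peracid is kept near stoichiometric at low temperature.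

Step 10
Reactants: 16 8-{[5,7-bis(benzyloxy)-2-oxo-2H-chromen-8-yl]oxy}-7-methoxychroman-2-one
Product: 17 5,7-bis(benzyloxy)-8-[(7-methoxy-2-oxo-2H-chromen-8-yl)oxy]-2H-chromen-2-one
Conditions: DDQ (2 equiv), 1,4-dioxane, reflux
Reagents that add atoms: none
Why: DDQ dehydrogenation of a 3,4-dihydrocoumarin: hydride is abstracted from the benzylic C4, which is para to the 7-methoxy donor, and loss of the C3 proton gives the aromatic pyranone; aryl benzyl ethers are slow to react with DDQ in anhydrous dioxane.

Step 11
Reactants: 17 5,7-bis(benzyloxy)-8-[(7-methoxy-2-oxo-2H-chromen-8-yl)oxy]-2H-chromen-2-one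
Product: 18 5,7-dihydroxy-8-[(7-methoxy-2-oxo-2H-chromen-8-yl)oxy]-2H-chromen-2-one (CNP0305396.0)
Conditions: BCl3, C6HMe5, CH2Cl2, −78 → −40 °C; then H2O
Reagents that add atoms: none
Why: Lewis acid debenzylation of aryl benzyl ethers with pentamethylbenzene as a non-basic benzyl cation scavenger is selective at low temperature; the unchelated methyl ether, the diaryl ether and both lactones should survive, and the scavenger prevents C-benzylation at C6.

**Compound list**

1 | 2-fluoro-3-methoxybenzaldehyde | COc1cccc(C=O)c1F | starting material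
2 | vinylmagnesium bromide | C=C[Mg]Br | starting material
3 | rac-1-(2-fluoro-3-methoxyphenyl)prop-2-en-1-ol | COc1cccc(C(O)C=C)c1F | intermediate
4 | 1-(2-fluoro-3-methoxyphenyl)prop-2-en-1-one | COc1cccc(C(=O)C=C)c1F | intermediate
5 | 7-fluoro-6-methoxyindan-1-one | COc1ccc2CCC(=O)c2c1F | intermediate
6 | 2,4,6-trihydroxybenzaldehyde | O=Cc1c(O)cc(O)cc1O | starting material
7 | ethyl (triphenylphosphoranylidene)acetate | CCOC(=O)C=P(c1ccccc1)(c1ccccc1)c1ccccc1 | starting material
8 | ethyl (E)-3-(2,4,6-trihydroxyphenyl)acrylate | CCOC(=O)/C=C/c1c(O)cc(O)cc1O | intermediate (not isolated)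
9 | 5,7-dihydroxy-2H-chromen-2-one | O=c1ccc2c(O)cc(O)cc2o1 | intermediate
10 | 5,7-bis(benzyloxy)-2H-chromen-2-one | O=c1ccc2c(OCc3ccccc3)cc(OCc3ccccc3)cc2o1 | intermediate
11 | N-{[5,7-bis(benzyloxy)-2-oxo-2H-chromen-8-yl]methylidene}-N-methylmethanaminium chloride | C[N+](C)=Cc1c(OCc2ccccc2)cc(OCc2ccccc2)c2ccc(=O)oc12.[Cl-] | intermediate (not isolated)
12 | 5,7-bis(benzyloxy)-2-oxo-2H-chromene-8-carbaldehyde | O=Cc1c(OCc2ccccc2)cc(OCc2ccccc2)c2ccc(=O)oc12 | intermediate
13 | 5,7-bis(benzyloxy)-2-oxo-2H-chromen-8-yl formate | O=COc1c(OCc2ccccc2)cc(OCc2ccccc2)c2ccc(=O)oc12 | intermediate (not isolated)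
14 | 5,7-bis(benzyloxy)-8-hydroxy-2H-chromen-2-one | Oc1c(OCc2ccccc2)cc(OCc2ccccc2)c2ccc(=O)oc12 | intermediate
15 | 7-{[5,7-bis(benzyloxy)-2-oxo-2H-chromen-8-yl]oxy}-6-methoxyindan-1-one | COc1ccc2CCC(=O)c2c1Oc1c(OCc2ccccc2)cc(OCc2ccccc2)c2ccc(=O)oc12 | intermediate
16 | 8-{[5,7-bis(benzyloxy)-2-oxo-2H-chromen-8-yl]oxy}-7-methoxychroman-2-one | COc1ccc2CCC(=O)Oc2c1Oc1c(OCc2ccccc2)cc(OCc2ccccc2)c2ccc(=O)oc12 | intermediate
17 | 5,7-bis(benzyloxy)-8-[(7-methoxy-2-oxo-2H-chromen-8-yl)oxy]-2H-chromen-2-one | COc1ccc2ccc(=O)oc2c1Oc1c(OCc2ccccc2)cc(OCc2ccccc2)c2ccc(=O)oc12 | intermediate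
18 | 5,7-dihydroxy-8-[(7-methoxy-2-oxo-2H-chromen-8-yl)oxy]-2H-chromen-2-one | COc1ccc2ccc(=O)oc2c1Oc1c(O)cc(O)c2ccc(=O)oc12 | target

**Totals**

Total step count: 11. Longest linear sequence: 8 steps (6 → 18 through steps 4–11); the other branch (1 → 5) has 3 steps before the union.

**Steps most likely to fail**

Step 8. The doubly flanked phenoxide may attack too slowly at a carbon that itself lies between a methoxy group and the ring carbonyl, and the enolisable indanone may self-condense under carbonate in the meantime. The fallback makes the ether by copper catalysis. It sets out from phenol 14 and comes back at 15. The coupling partner is built from purchased 2-bromo-3-methoxybenzaldehyde F1 by the operations of steps 1–3: vinylmagnesium bromide should give rac-1-(2-bromo-3-methoxyphenyl)prop-2-en-1-ol F2, Dess–Martin oxidation 1-(2-bromo-3-methoxyphenyl)prop-2-en-1-one F3, and CF3SO3H cyclisation 7-bromo-6-methoxyindan-1-one F4. Ullmann-type coupling of F4 with 14 (CuI, picolinic acid, K3PO4, DMSO, 80–90 °C), assisted by the ortho carbonyl, should then give 15.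

Step 9. The methylene could migrate instead of the aryl carbon, peracid addition to the peri-flanked ketone could be sluggish, or the peracid could hydroxylate the benzyloxy-substituted arene of unit B. The fallback inserts the oxygen at an aldehyde and builds the lactone ring of unit A by olefination. It sets out from phenol 14 and aldehyde 1 and comes back at 17, bypassing steps 9 and 10.
- SNAr of 14 on the non-enolisable, more activated aldehyde 1 (K2CO3, DMF, 100 °C) should give 2-{[5,7-bis(benzyloxy)-2-oxo-2H-chromen-8-yl]oxy}-3-methoxybenzaldehyde F5.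
- Dakin oxidation with mCPBA should give 2-{[5,7-bis(benzyloxy)-2-oxo-2H-chromen-8-yl]oxy}-3-methoxyphenyl formate F6, which is methanolysed in the same flask (Et3N, MeOH) to 5,7-bis(benzyloxy)-8-(2-hydroxy-6-methoxyphenoxy)-2H-chromen-2-one F7.
- Magnesium-mediated ortho-formylation (MgCl2, Et3N, paraformaldehyde, MeCN, reflux) at the only free ortho position should give 3-{[5,7-bis(benzyloxy)-2-oxo-2H-chromen-8-yl]oxy}-2-hydroxy-4-methoxybenzaldehyde F8.
- Wittig reaction with ylide 7 in refluxing PhNEt2, passing through ethyl (E)-3-(3-{[5,7-bis(benzyloxy)-2-oxo-2H-chromen-8-yl]oxy}-2-hydroxy-4-methoxyphenyl)acrylate F9, should lactonise to 17.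

Step 10. Dehydrogenation may stop short, or the quinone may oxidise the benzyl ethers on prolonged heating. The fallback introduces the double bond through enolate chemistry. It sets out from 16 and comes back at 17. Enolate selenation (LiN(SiMe3)2, THF, −78 °C; then PhSeCl) should give rac-8-{[5,7-bis(benzyloxy)-2-oxo-2H-chromen-8-yl]oxy}-7-methoxy-3-(phenylselanyl)chroman-2-one F10. Oxidation (H2O2, pyridine, CH2Cl2, 0 °C → rt) should give rac-8-{[5,7-bis(benzyloxy)-2-oxo-2H-chromen-8-yl]oxy}-7-methoxy-3-(phenylseleninyl)chroman-2-one F11, which is not isolated and should undergo syn-elimination towards C4 to give 17.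

**Further compounds**

F1 | step 8 | 2-bromo-3-methoxybenzaldehyde | COc1cccc(C=O)c1Br
F2 | step 8 | rac-1-(2-bromo-3-methoxyphenyl)prop-2-en-1-ol | COc1cccc(C(O)C=C)c1Br
F3 | step 8 | 1-(2-bromo-3-methoxyphenyl)prop-2-en-1-one | COc1cccc(C(=O)C=C)c1Br
F4 | step 8 | 7-bromo-6-methoxyindan-1-one | COc1ccc2CCC(=O)c2c1Br
F5 | step 9 | 2-{[5,7-bis(benzyloxy)-2-oxo-2H-chromen-8-yl]oxy}-3-methoxybenzaldehyde | COc1cccc(C=O)c1Oc1c(OCc2ccccc2)cc(OCc2ccccc2)c2ccc(=O)oc12
F6 | step 9 | 2-{[5,7-bis(benzyloxy)-2-oxo-2H-chromen-8-yl]oxy}-3-methoxyphenyl formate | COc1cccc(OC=O)c1Oc1c(OCc2ccccc2)cc(OCc2ccccc2)c2ccc(=O)oc12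
F7 | step 9 | 5,7-bis(benzyloxy)-8-(2-hydroxy-6-methoxyphenoxy)-2H-chromen-2-one | COc1cccc(O)c1Oc1c(OCc2ccccc2)cc(OCc2ccccc2)c2ccc(=O)oc12
F8 | step 9 | 3-{[5,7-bis(benzyloxy)-2-oxo-2H-chromen-8-yl]oxy}-2-hydroxy-4-methoxybenzaldehyde | COc1ccc(C=O)c(O)c1Oc1c(OCc2ccccc2)cc(OCc2ccccc2)c2ccc(=O)oc12
F9 | step 9 | ethyl (E)-3-(3-{[5,7-bis(benzyloxy)-2-oxo-2H-chromen-8-yl]oxy}-2-hydroxy-4-methoxyphenyl)acrylate | CCOC(=O)/C=C/c1ccc(OC)c(Oc2c(OCc3ccccc3)cc(OCc3ccccc3)c3ccc(=O)oc23)c1O
F10 | step 10 | rac-8-{[5,7-bis(benzyloxy)-2-oxo-2H-chromen-8-yl]oxy}-7-methoxy-3-(phenylselanyl)chroman-2-one | COc1ccc2CC([Se]c3ccccc3)C(=O)Oc2c1Oc1c(OCc2ccccc2)cc(OCc2ccccc2)c2ccc(=O)oc12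
F11 | step 10 | rac-8-{[5,7-bis(benzyloxy)-2-oxo-2H-chromen-8-yl]oxy}-7-methoxy-3-(phenylseleninyl)chroman-2-one | COc1ccc2CC([Se](=O)c3ccccc3)C(=O)Oc2c1Oc1c(OCc2ccccc2)cc(OCc2ccccc2)c2ccc(=O)oc12
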